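**Retrosynthetic overview**
- The para-quinone comes from the hydroquinone (Ag2O), which comes from its bis-TIPS ether (fluoride). The senecioate comes from the (S)-carbinol and 3-methylbut-2-enoic acid (Steglich).
- The prenyl terminus comes from an allyl carbinol by cross-metathesis with 2-methylbut-2-ene.
- The key C–C bond (carbinol carbon to CH2) comes from Brown asymmetric allylboration of a 5-arylfuran-3-carbaldehyde. This sets the only stereocentre, (S).
- The aryl–furan bond comes from Suzuki–Miyaura coupling of bis-TIPS-protected bromohydroquinone with (4-formylfuran-2-yl)boronic acid.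
- Rings: the benzene and furan rings are bought intact and no ring is constructed. The quinone ring is unveiled last by oxidation of the benzene ring.

Assumption: the stereocentre of the target is read as (S) (O > furyl > CH2 > H), and the allylborane is bought as its 1 M pentane solution.

**Route**

Step 1
Reactants: 1 2-bromobenzene-1,4-diol (bromohydroquinone)
Product: 2 2-bromo-1,4-bis(triisopropylsilyloxy)benzene
Conditions: TIPSCl, imidazole, DMF, 0 °C to rt, N2
Reagents that add atoms: triisopropylsilyl chloride, CC(C)[Si](Cl)(C(C)C)C(C)C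
Why: Imidazole-promoted silyl ether formation caps both phenols with a group that survives aqueous base, the allylborane and the Ru carbene, yet is removed by fluoride at the end without touching ester, alkene or furan.

Step 2
Reactants: 2 2-bromo-1,4-bis(triisopropylsilyloxy)benzene; 3 (4-formylfuran-2-yl)boronic acid
Product: 4 5-[2,5-bis(triisopropylsilyloxy)phenyl]furan-3-carbaldehyde
Conditions: Pd(OAc)2 (3 mol%), SPhos (6 mol%), K3PO4, THF/H2O 5:1, 50 °C
Reagents that add atoms: none
Why: Suzuki–Miyaura coupling, in which zerovalent palladium bearing the bulky electron-rich biarylphosphine inserts into the hindered C–Br bond and transmetallates fast enough at 50 °C to outrun protodeboronation of the 2-furylboronic acid, while the aldehyde and aryl silyl ethers are inert to aqueous K3PO4.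

Step 3
Reactants: 4 5-[2,5-bis(triisopropylsilyloxy)phenyl]furan-3-carbaldehyde; 5 (−)-B-allyldiisopinocampheylborane (the reagent derived from (+)-α-pinene)
Product: 7 (S)-1-{5-[2,5-bis(triisopropylsilyloxy)phenyl]furan-3-yl}but-3-en-1-ol, via borinate ester 6 (not isolated)
Conditions: Et2O/pentane, −78 °C, 3 h; then NaOH, H2O2, 0 °C to rt
Reagents that add atoms: none
Why: Brown asymmetric allylboration (carbonyl allylation) through a closed six-membered chair transition state, in which the isopinocampheyl groups from (+)-α-pinene direct allyl transfer to the Si face of the aldehyde and so give the (S)-carbinol of an aryl aldehyde (typically ≥ 94% ee) after oxidative cleavage of the B–O bond.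

Step 4
Reactants: 7 (S)-1-{5-[2,5-bis(triisopropylsilyloxy)phenyl]furan-3-yl}but-3-en-1-ol; 8 2-methylbut-2-ene
Product: 9 (S)-1-{5-[2,5-bis(triisopropylsilyloxy)phenyl]furan-3-yl}-4-methylpent-3-en-1-ol
Conditions: second-generation Grubbs catalyst RuCl2(=CHPh)(PCy3)(1,3-dimesitylimidazolidin-2-ylidene) (5 mol%), CH2Cl2/2-methylbut-2-ene (large excess), 40 °C, sealed tube
Reagents that add atoms: none
Why: Olefin cross-metathesis exchanges the terminal CH2 for the isopropylidene of the excess 2-methylbut-2-ene with loss of propene, building the prenyl group without touching the carbinol stereocentre, the furan or the silyl ethers.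

Step 5
Reactants: 9 (S)-1-{5-[2,5-bis(triisopropylsilyloxy)phenyl]furan-3-yl}-4-methylpent-3-en-1-ol; 10 3-methylbut-2-enoic acid (senecioic acid)
Product: 11 (S)-1-{5-[2,5-bis(triisopropylsilyloxy)phenyl]furan-3-yl}-4-methylpent-3-en-1-yl 3-methylbut-2-enoate
Conditions: DCC, DMAP, CH2Cl2, 0 °C to rt
Reagents that add atoms: none
Why: Steglich esterification acylates the secondary alcohol at oxygen with retention of configuration and avoids the vinylketene pathway by which senecioyl chloride deconjugates under amine bases.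

Step 6
Reactants: 11 (S)-1-{5-[2,5-bis(triisopropylsilyloxy)phenyl]furan-3-yl}-4-methylpent-3-en-1-yl 3-methylbut-2-enoate
Product: 12 (S)-1-[5-(2,5-dihydroxyphenyl)furan-3-yl]-4-methylpent-3-en-1-yl 3-methylbut-2-enoate
Conditions: TBAF, AcOH (1:1), THF, 0 °C, argon; used directly
Reagents that add atoms: none
Why: Fluoride-induced desilylation is driven by the strong Si–F bond and the good phenoxide leaving group, and the acetic acid buffer keeps the medium non-basic so the ester and the stereocentre are untouched.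

Step 7
Reactants: 12 (S)-1-[5-(2,5-dihydroxyphenyl)furan-3-yl]-4-methylpent-3-en-1-yl 3-methylbut-2-enoate
Product: 13 (S)-1-[5-(3,6-dioxocyclohexa-1,4-dien-1-yl)furan-3-yl]-4-methylpent-3-en-1-yl 3-methylbut-2-enoate
Conditions: Ag2O, MgSO4, Et2O, rt, dark, 30 min
Reagents that add atoms: none
Why: Hydroquinone-to-quinone oxidation by Ag2O under neutral anhydrous conditions removes two hydrogens from the ring and leaves the furan, the trisubstituted alkene, the ester and the stereocentre unchanged.

**Compound list**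
1 | 2-bromobenzene-1,4-diol | Oc1ccc(O)c(Br)c1 | starting material
2 | 2-bromo-1,4-bis(triisopropylsilyloxy)benzene | CC(C)[Si](Oc1ccc(O[Si](C(C)C)(C(C)C)C(C)C)c(Br)c1)(C(C)C)C(C)C | intermediate
3 | (4-formylfuran-2-yl)boronic acid | O=Cc1coc(B(O)O)c1 | starting material
4 | 5-[2,5-bis(triisopropylsilyloxy)phenyl]furan-3-carbaldehyde | O=Cc1coc(-c2cc(O[Si](C(C)C)(C(C)C)C(C)C)ccc2O[Si](C(C)C)(C(C)C)C(C)C)c1 | intermediate
5 | (−)-B-allyldiisopinocampheylborane, derived from (+)-α-pinene | C=CCB([C@@H]1C[C@@H]2C[C@H]([C@H]1C)C2(C)C)[C@@H]1C[C@@H]2C[C@H]([C@H]1C)C2(C)C | starting material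
6 | (S)-1-{5-[2,5-bis(triisopropylsilyloxy)phenyl]furan-3-yl}but-3-en-1-yl diisopinocampheylborinate | C=CC[C@H](OB([C@@H]1C[C@@H]2C[C@H]([C@H]1C)C2(C)C)[C@@H]1C[C@@H]2C[C@H]([C@H]1C)C2(C)C)c1coc(-c2cc(O[Si](C(C)C)(C(C)C)C(C)C)ccc2O[Si](C(C)C)(C(C)C)C(C)C)c1 | intermediate
7 | (S)-1-{5-[2,5-bis(triisopropylsilyloxy)phenyl]furan-3-yl}but-3-en-1-ol | C=CC[C@H](O)c1coc(-c2cc(O[Si](C(C)C)(C(C)C)C(C)C)ccc2O[Si](C(C)C)(C(C)C)C(C)C)c1 | intermediate
8 | 2-methylbut-2-ene | CC=C(C)C | starting material
9 | (S)-1-{5-[2,5-bis(triisopropylsilyloxy)phenyl]furan-3-yl}-4-methylpent-3-en-1-ol | CC(C)=CC[C@H](O)c1coc(-c2cc(O[Si](C(C)C)(C(C)C)C(C)C)ccc2O[Si](C(C)C)(C(C)C)C(C)C)c1 | intermediate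
10 | 3-methylbut-2-enoic acid | CC(C)=CC(=O)O | starting material
11 | (S)-1-{5-[2,5-bis(triisopropylsilyloxy)phenyl]furan-3-yl}-4-methylpent-3-en-1-yl 3-methylbut-2-enoate | CC(C)=CC[C@H](OC(=O)C=C(C)C)c1coc(-c2cc(O[Si](C(C)C)(C(C)C)C(C)C)ccc2O[Si](C(C)C)(C(C)C)C(C)C)c1 | intermediate
12 | (S)-1-[5-(2,5-dihydroxyphenyl)furan-3-yl]-4-methylpent-3-en-1-yl 3-methylbut-2-enoate | CC(C)=CC[C@H](OC(=O)C=C(C)C)c1coc(-c2cc(O)ccc2O)c1 | intermediate
13 | (S)-1-[5-(3,6-dioxocyclohexa-1,4-dien-1-yl)furan-3-yl]-4-methylpent-3-en-1-yl 3-methylbut-2-enoate | CC(C)=CC[C@H](OC(=O)C=C(C)C)c1coc(C2=CC(=O)C=CC2=O)c1 | target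

**Totals**
Total step count: 7. Longest linear sequence: 7 steps (1 to 13).

**Three steps most likely to fail**

Step 2 (Suzuki coupling). The 2-furylboronic acid 3 can protodeboronate before the hindered, electron-rich bromide 2 has reacted. The fallback reverses the polarity of the coupling; it sets out from 2 and comes back at 4. Miyaura borylation of 2 (B2pin2, Pd(dppf)Cl2, KOAc, dioxane, 90 °C) gives 2-[2,5-bis(triisopropylsilyloxy)phenyl]-4,4,5,5-tetramethyl-1,3,2-dioxaborolane F1. This stable arylboronate is coupled with purchased methyl 5-bromofuran-3-carboxylate F2 (Pd(PPh3)4, K3PO4, dioxane/H2O, 80 °C) to give methyl 5-[2,5-bis(triisopropylsilyloxy)phenyl]furan-3-carboxylate F3. Reduction with (Me2CHCH2)2AlH (CH2Cl2, −78 to 0 °C) gives {5-[2,5-bis(triisopropylsilyloxy)phenyl]furan-3-yl}methanol F4, and MnO2 (CH2Cl2, rt) oxidises this furylic alcohol to aldehyde 4.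

Step 3 (asymmetric allylboration). The enantiomeric excess may stay near 92–96%, short of single-enantiomer quality, and isopinocampheol can be hard to remove. The fallback replaces reagent control by a kinetic resolution; it sets out from 4 and comes back at 7. Allylmagnesium bromide (THF, −78 °C) gives racemic 1-{5-[2,5-bis(triisopropylsilyloxy)phenyl]furan-3-yl}but-3-en-1-ol F5. Burkholderia cepacia lipase with vinyl acetate in t-BuOMe (30 °C, stopped at about 55% conversion) acylates the (R)-enantiomer, with the aryl group as the large substituent, to (R)-1-{5-[2,5-bis(triisopropylsilyloxy)phenyl]furan-3-yl}but-3-en-1-yl acetate F6. This is removed by chromatography and leaves the unreacted (S)-alcohol 7. The same resolution can polish material of insufficient ee from step 3.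

Step 4 (cross-metathesis). The free homoallylic, furylic carbinol can stall the catalyst or isomerise via Ru–H species to the ketone. The fallback masks the alcohol as the final ester before metathesis; it sets out from 7 and comes back at 11. Steglich esterification of 7 with 10 (DCC, DMAP, CH2Cl2) gives (S)-1-{5-[2,5-bis(triisopropylsilyloxy)phenyl]furan-3-yl}but-3-en-1-yl 3-methylbut-2-enoate F7. Cross-metathesis of F7 with 8 (second-generation Hoveyda–Grubbs catalyst RuCl2(=CH-C6H4-2-OCHMe2)(1,3-dimesitylimidazolidin-2-ylidene), CH2Cl2, 40 °C) then gives 11 directly, because the trisubstituted electron-poor senecioate alkene is inert to metathesis. Steps 6 and 7 follow unchanged.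

**Further compounds**
F1 | step 2 | 2-[2,5-bis(triisopropylsilyloxy)phenyl]-4,4,5,5-tetramethyl-1,3,2-dioxaborolane | CC(C)[Si](Oc1ccc(O[Si](C(C)C)(C(C)C)C(C)C)c(B2OC(C)(C)C(C)(C)O2)c1)(C(C)C)C(C)C
F2 | step 2 | methyl 5-bromofuran-3-carboxylate (purchased) | COC(=O)c1coc(Br)c1
F3 | step 2 | methyl 5-[2,5-bis(triisopropylsilyloxy)phenyl]furan-3-carboxylate | COC(=O)c1coc(-c2cc(O[Si](C(C)C)(C(C)C)C(C)C)ccc2O[Si](C(C)C)(C(C)C)C(C)C)c1
F4 | step 2 | {5-[2,5-bis(triisopropylsilyloxy)phenyl]furan-3-yl}methanol | OCc1coc(-c2cc(O[Si](C(C)C)(C(C)C)C(C)C)ccc2O[Si](C(C)C)(C(C)C)C(C)C)c1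
F5 | step 3 | racemic 1-{5-[2,5-bis(triisopropylsilyloxy)phenyl]furan-3-yl}but-3-en-1-ol | C=CCC(O)c1coc(-c2cc(O[Si](C(C)C)(C(C)C)C(C)C)ccc2O[Si](C(C)C)(C(C)C)C(C)C)c1
F6 | step 3 | (R)-1-{5-[2,5-bis(triisopropylsilyloxy)phenyl]furan-3-yl}but-3-en-1-yl acetate | C=CC[C@@H](OC(C)=O)c1coc(-c2cc(O[Si](C(C)C)(C(C)C)C(C)C)ccc2O[Si](C(C)C)(C(C)C)C(C)C)c1
F7 | step 4 | (S)-1-{5-[2,5-bis(triisopropylsilyloxy)phenyl]furan-3-yl}but-3-en-1-yl 3-methylbut-2-enoate | C=CC[C@H](OC(=O)C=C(C)C)c1coc(-c2cc(O[Si](C(C)C)(C(C)C)C(C)C)ccc2O[Si](C(C)C)(C(C)C)C(C)C)c1
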